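The route rests on cutting both bonds of the oxirane CH2: its C–C bond to the quaternary benzylic carbon C2 and its C–O bond. C2 already bears the benzene ring (ring A), the ring oxygen and the CH2O arm, so it is the carbonyl carbon of an α-oxygenated aryl ketone. One operation, enantioselective methylene transfer from dimethylsulfoxonium methylide under LaLi3(binaphthoxide)3, builds the oxirane (ring B), both bonds and the only stereocentre. The precursor is aryl ketone 9, which carries the benzylic pentanoate, the phenol as a triisopropylsilyl ether and the α-oxygen as a tert-butyldimethylsilyl ether.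

Key step: step 6

Assumption: LaLi3[(S)-binaphthoxide]3 is taken to deliver the methylene to the Si face of ketone 9 (O > CH2OSi > aryl), as expected if CH2OSi sits where methyl sits in aryl methyl ketones; if a pilot run shows the opposite sense, the (R)-binaphthoxide complex is used and nothing else changes.

Step 1
Reactants: 1 2'-hydroxy-4'-methylacetophenone
Product: 2 4'-methyl-2'-(triisopropylsilyloxy)acetophenone
Conditions: TIPSCl, imidazole, DMF, rt → 40 °C
Reagents that add atoms: triisopropylsilyl chloride, CC(C)[Si](Cl)(C(C)C)C(C)C
Why: Imidazole-promoted O-silylation of the phenol (silyl ether formation); the hydrogen bond to the ortho acetyl group only slows it, and the bulky triisopropylsilyl group is chosen because it must later resist carboxylate, binaphthoxide and the ylide.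

Step 2
Reactants: 2 4'-methyl-2'-(triisopropylsilyloxy)acetophenone
Product: 3 4'-(bromomethyl)-2'-(triisopropylsilyloxy)acetophenone
Conditions: NBS (1.05 equiv), AIBN (cat.), PhCF3, 80 °C
Reagents that add atoms: N-bromosuccinimide, O=C1CCC(=O)N1Br
Why: Wohl–Ziegler bromination: the bromine atom abstracts the benzylic hydrogen of the ring methyl group, the weakest C–H bond present, whereas this electrophilic radical avoids the electron-poor acetyl C–H bonds, and the low Br2 level in a non-polar solvent disfavours ionic bromination of the ring or of the ketone.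

Step 3
Reactants: 3 4'-(bromomethyl)-2'-(triisopropylsilyloxy)acetophenone; 4 pentanoic acid
Product: 6 4-acetyl-3-(triisopropylsilyloxy)benzyl pentanoate, via cesium pentanoate 5 (not isolated)
Conditions: Cs2CO3 (0.6 equiv), 4 (1.3 equiv), MeCN, rt
Reagents that add atoms: none
Why: SN2 displacement of the benzylic bromide by carboxylate 5 (ester formation by carboxylate alkylation), run with the acid in slight excess over Cs2CO3 so that the medium stays too weakly basic to strip the hindered aryl silyl ether or to enolise the ketone.

Step 4
Reactants: 6 4-acetyl-3-(triisopropylsilyloxy)benzyl pentanoate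
Product: 7 4-[1-(tert-butyldimethylsilyloxy)ethenyl]-3-(triisopropylsilyloxy)benzyl pentanoate
Conditions: TBSOTf, Et3N, CH2Cl2, 0 °C
Reagents that add atoms: tert-butyldimethylsilyl triflate, CC(C)(C)[Si](C)(C)OS(=O)(=O)C(F)(F)F
Why: Soft enolisation (silyl enol ether formation): TBSOTf silylates the ketone oxygen and Et3N removes a proton from the only α-carbon, the acetyl methyl, while the far less basic ester carbonyl is left alone at 0 °C.

Step 5
Reactants: 7 4-[1-(tert-butyldimethylsilyloxy)ethenyl]-3-(triisopropylsilyloxy)benzyl pentanoate
Product: 9 4-[2-(tert-butyldimethylsilyloxy)acetyl]-3-(triisopropylsilyloxy)benzyl pentanoate, via 2-silyloxyoxirane 8 (not isolated)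
Conditions: mCPBA, CH2Cl2, −20 → 0 °C
Reagents that add atoms: 3-chloroperbenzoic acid, OOC(=O)c1cccc(Cl)c1
Why: Rubottom oxidation: the peracid epoxidises the electron-rich enol ether double bond much faster than it attacks anything else in the molecule, and the 2-silyloxyoxirane 8 opens to a benzylic oxocarbenium ion in which the TBS group shifts 1,4 from oxygen to oxygen, which should give the α-silyloxy ketone with the bulky silyl group retained.

Step 6
Reactants: 9 4-[2-(tert-butyldimethylsilyloxy)acetyl]-3-(triisopropylsilyloxy)benzyl pentanoate; 10 trimethylsulfoxonium chloride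
Product: 13 4-[(2S)-2-(tert-butyldimethylsilyloxymethyl)oxiran-2-yl]-3-(triisopropylsilyloxy)benzyl pentanoate, via dimethylsulfoxonium methylide 11 (not isolated), via betaine alkoxide 12 (not isolated)
Conditions: 10, NaH, THF, reflux, filtered; then 9, ylide solution (1.2 equiv), LaLi3[(S)-binaphthoxide]3 (10 mol %), (2,4,6-(MeO)3C6H2)3P=O (10 mol %), 5 Å MS, THF, rt
Reagents that add atoms: none
Why: The trivalent lanthanum centre of the catalyst binds and activates the ketone oxygen of 9 while a lithium binaphthoxide unit, opened up by the phosphine oxide, holds ylide 11, so that the ylide carbon adds to the carbonyl carbon to give betaine alkoxide 12, whose oxygen then displaces dimethyl sulfoxide from the neighbouring CH2. The closest known reaction is the catalytic asymmetric Corey–Chaykovsky epoxidation of aryl and alkyl methyl ketones with this ylide and this catalyst system, applied here to a ketone whose small flank is CH2OSi instead of methyl. The oxirane closes in 3-exo-tet mode. The new quaternary stereocentre is set under catalyst control by the chiral binaphthoxide pocket, which is expected to leave the Si face open and so give the (S) oxirane. The step needs face selection and attack at the ketone only: the flat aryl ring and the tetrahedral CH2OSi arm differ enough in shape for the pocket to tell them apart, the ketone is made more electrophilic by its α-oxygen while the alkyl pentanoate is too poor an acylating agent for a sulfoxonium ylide at room temperature, and both other oxygens are silyl ethers, so nothing can acylate the ylide or shift to the betaine oxygen (a 1,4 oxygen-to-oxygen shift of the bulky TBS group should be slower than ring closure). The ylide is made from the chloride because NaCl drops out of THF, whereas a soluble iodide salt could exchange into the lithium sites of the catalyst.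

Step 7
Reactants: 13 4-[(2S)-2-(tert-butyldimethylsilyloxymethyl)oxiran-2-yl]-3-(triisopropylsilyloxy)benzyl pentanoate; 14 isobutyric anhydride
Product: 16 4-[(2S)-2-(tert-butyldimethylsilyloxymethyl)oxiran-2-yl]-3-(2-methylpropanoyloxy)benzyl pentanoate, via cesium phenoxide 15 (not isolated)
Conditions: CsF (1.2 equiv), 14 (3 equiv), DMF, 0 °C → rt
Reagents that add atoms: none
Why: Fluoride-triggered exchange of an aryl silyl ether for an aryl ester: fluoride attacks the silicon whose oxygen is the better leaving group, the aryl one, and phenoxide 15 is acylated at once by the anhydride present in excess, so that it has no time to ionise the benzylic C–O bond of the oxirane (closure onto the oxirane CH2 would be 5-endo and slow in any case), while the neopentyl-type primary TBS ether and the alkyl esters should not be touched by CsF at this temperature.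

Step 8
Reactants: 16 4-[(2S)-2-(tert-butyldimethylsilyloxymethyl)oxiran-2-yl]-3-(2-methylpropanoyloxy)benzyl pentanoate
Product: 17 4-[(2R)-2-(hydroxymethyl)oxiran-2-yl]-3-(2-methylpropanoyloxy)benzyl pentanoate (same spatial arrangement as 16; the descriptor changes only because CH2OH ranks below the ring CH2)
Conditions: Et3N·3HF, MeCN, rt
Reagents that add atoms: none
Why: Desilylation with a weakly acidic fluoride source: Et3N·3HF cleaves the primary TBS ether without ever forming an alkoxide, so the isobutyryl group should stay on the aryl oxygen, and the reagent is not acidic enough at room temperature to open an oxirane whose benzylic carbon is flanked by two CH2O groups and an acyloxy-substituted ring.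

Step 9
Reactants: 17 4-[(2R)-2-(hydroxymethyl)oxiran-2-yl]-3-(2-methylpropanoyloxy)benzyl pentanoate
Product: 18 4-[(2S)-2-(acetoxymethyl)oxiran-2-yl]-3-(2-methylpropanoyloxy)benzyl pentanoate (CNP0107520.1)
Conditions: Ac2O, pyridine, DMAP (cat.), CH2Cl2, 0 °C
Reagents that add atoms: acetic anhydride, CC(=O)OC(C)=O
Why: Acylation of the primary alcohol through the acylpyridinium ion (DMAP-catalysed esterification), fast enough at 0 °C to outrun intramolecular transfer of the aryl ester and without effect on the oxirane or its stereocentre.

Compound list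
1 | 2'-hydroxy-4'-methylacetophenone | CC(=O)c1ccc(C)cc1O | starting material
2 | 4'-methyl-2'-(triisopropylsilyloxy)acetophenone | CC(=O)c1ccc(C)cc1O[Si](C(C)C)(C(C)C)C(C)C | intermediate
3 | 4'-(bromomethyl)-2'-(triisopropylsilyloxy)acetophenone | CC(=O)c1ccc(CBr)cc1O[Si](C(C)C)(C(C)C)C(C)C | intermediate
4 | pentanoic acid | CCCCC(=O)O | starting material
5 | cesium pentanoate (not isolated) | CCCCC(=O)[O-].[Cs+] | intermediate
6 | 4-acetyl-3-(triisopropylsilyloxy)benzyl pentanoate | CCCCC(=O)OCc1ccc(C(C)=O)c(O[Si](C(C)C)(C(C)C)C(C)C)c1 | intermediate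
7 | 4-[1-(tert-butyldimethylsilyloxy)ethenyl]-3-(triisopropylsilyloxy)benzyl pentanoate | CCCCC(=O)OCc1ccc(C(=C)O[Si](C)(C)C(C)(C)C)c(O[Si](C(C)C)(C(C)C)C(C)C)c1 | intermediate
8 | 4-[2-(tert-butyldimethylsilyloxy)oxiran-2-yl]-3-(triisopropylsilyloxy)benzyl pentanoate, racemic (not isolated) | CCCCC(=O)OCc1ccc(C2(O[Si](C)(C)C(C)(C)C)CO2)c(O[Si](C(C)C)(C(C)C)C(C)C)c1 | intermediate
9 | 4-[2-(tert-butyldimethylsilyloxy)acetyl]-3-(triisopropylsilyloxy)benzyl pentanoate | CCCCC(=O)OCc1ccc(C(=O)CO[Si](C)(C)C(C)(C)C)c(O[Si](C(C)C)(C(C)C)C(C)C)c1 | intermediate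
10 | trimethylsulfoxonium chloride | C[S+](C)(C)=O.[Cl-] | starting material
11 | dimethylsulfoxonium methylide (not isolated) | C[S+](C)(=O)[CH2-] | intermediate
12 | (R)-configured betaine alkoxide, (2R)-1-(tert-butyldimethylsilyloxy)-3-(dimethylsulfoxonio)-2-[4-(pentanoyloxymethyl)-2-(triisopropylsilyloxy)phenyl]propan-2-olate (not isolated) | CCCCC(=O)OCc1ccc([C@@]([O-])(CO[Si](C)(C)C(C)(C)C)C[S+](C)(C)=O)c(O[Si](C(C)C)(C(C)C)C(C)C)c1 | intermediate
13 | 4-[(2S)-2-(tert-butyldimethylsilyloxymethyl)oxiran-2-yl]-3-(triisopropylsilyloxy)benzyl pentanoate | CCCCC(=O)OCc1ccc([C@@]2(CO[Si](C)(C)C(C)(C)C)CO2)c(O[Si](C(C)C)(C(C)C)C(C)C)c1 | intermediate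
14 | isobutyric anhydride | CC(C)C(=O)OC(=O)C(C)C | starting material
15 | cesium 2-[(2S)-2-(tert-butyldimethylsilyloxymethyl)oxiran-2-yl]-5-(pentanoyloxymethyl)phenoxide (not isolated) | CCCCC(=O)OCc1ccc([C@@]2(CO[Si](C)(C)C(C)(C)C)CO2)c([O-])c1.[Cs+] | intermediate
16 | 4-[(2S)-2-(tert-butyldimethylsilyloxymethyl)oxiran-2-yl]-3-(2-methylpropanoyloxy)benzyl pentanoate | CCCCC(=O)OCc1ccc([C@@]2(CO[Si](C)(C)C(C)(C)C)CO2)c(OC(=O)C(C)C)c1 | intermediate
17 | 4-[(2R)-2-(hydroxymethyl)oxiran-2-yl]-3-(2-methylpropanoyloxy)benzyl pentanoate | CCCCC(=O)OCc1ccc([C@@]2(CO)CO2)c(OC(=O)C(C)C)c1 | intermediate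
18 | 4-[(2S)-2-(acetoxymethyl)oxiran-2-yl]-3-(2-methylpropanoyloxy)benzyl pentanoate | CCCCC(=O)OCc1ccc([C@@]2(COC(C)=O)CO2)c(OC(=O)C(C)C)c1 | target

Total step count: 9. Longest linear sequence: 9 steps (1 → 18); compounds 4, 10 and 14 enter as purchased reagents.

Steps most likely to fail

1. Step 6. The likely failure is poor facial selectivity, because the CH2OSi flank is larger than the methyl group on which the selectivity of this catalyst class rests and the ortho silyloxy group twists the ring; conversion may also stall if the basic ylide enolises the ketone. The fallback sets out from 9 and comes back at 13, with the allylic hydroxyl group, not a catalyst pocket, directing the oxidant. Wittig methylenation of 9 (Ph3P=CH2 from Ph3PCH3Br and KOtBu, THF, 0 °C) should give the allyl silyl ether 4-[3-(tert-butyldimethylsilyloxy)prop-1-en-2-yl]-3-(triisopropylsilyloxy)benzyl pentanoate F1. Mild acid (PPTS, MeOH, rt), which spares the aryl silyl ether, should free the allylic alcohol 4-(3-hydroxyprop-1-en-2-yl)-3-(triisopropylsilyloxy)benzyl pentanoate F2. Sharpless asymmetric epoxidation (Ti(OiPr)4, D-(−)-diethyl tartrate, t-BuOOH, 4 Å MS, CH2Cl2, −20 °C) should then give the epoxy alcohol 4-[(2R)-2-(hydroxymethyl)oxiran-2-yl]-3-(triisopropylsilyloxy)benzyl pentanoate F3; the usual facial rule for the tartrate places the oxygen on the face that corresponds to 13. Silylation (TBSCl, imidazole, CH2Cl2, 0 °C) returns 13.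

2. Step 7. The likely failure is ionisation or opening of the oxirane by the liberated phenoxide before it is acylated, or concurrent loss of the primary silyl ether with acylation of the wrong oxygen. The fallback sets out from 13 and comes back at 16, and keeps the aryl oxygen protonated throughout instead of trapping an anion. Fluoride buffered with acetic acid (Bu4NF/AcOH 1:1, THF, −20 °C) should cleave the aryl silyl ether, far faster than the alkyl one, to the neutral phenol 4-[(2S)-2-(tert-butyldimethylsilyloxymethyl)oxiran-2-yl]-3-hydroxybenzyl pentanoate F4. This is acylated in a separate operation with isobutyryl chloride and pyridine in CH2Cl2 at −20 °C to give 16.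

3. Step 8. The likely failure is sluggish cleavage of the hindered primary silyl ether and, over the long exposure, shift of the isobutyryl group from the aryl oxygen to the freed hydroxyl or opening of the oxirane by HF. The fallback reverses the order of the two acylations so that a free hydroxyl never sits beside an aryl ester. It sets out from 9 and comes back at 18, and follows the first fallback through alkene F1 and allylic alcohol F2 to epoxy alcohol F3, whose hydroxyl is then not silylated. Acetylation of F3 (Ac2O, pyridine, DMAP, 0 °C) should give the acetate 4-[(2S)-2-(acetoxymethyl)oxiran-2-yl]-3-(triisopropylsilyloxy)benzyl pentanoate F5. Exchange of its only silyl ether with CsF and isobutyric anhydride 14 in DMF at 0 °C, through the cesium phenoxide cesium 2-[(2S)-2-(acetoxymethyl)oxiran-2-yl]-5-(pentanoyloxymethyl)phenoxide F6, should give 18 directly.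

Further compounds
F1 | step 6 | 4-[3-(tert-butyldimethylsilyloxy)prop-1-en-2-yl]-3-(triisopropylsilyloxy)benzyl pentanoate | CCCCC(=O)OCc1ccc(C(=C)CO[Si](C)(C)C(C)(C)C)c(O[Si](C(C)C)(C(C)C)C(C)C)c1
F2 | step 6 | 4-(3-hydroxyprop-1-en-2-yl)-3-(triisopropylsilyloxy)benzyl pentanoate | CCCCC(=O)OCc1ccc(C(=C)CO)c(O[Si](C(C)C)(C(C)C)C(C)C)c1
F3 | step 6 | 4-[(2R)-2-(hydroxymethyl)oxiran-2-yl]-3-(triisopropylsilyloxy)benzyl pentanoate | CCCCC(=O)OCc1ccc([C@@]2(CO)CO2)c(O[Si](C(C)C)(C(C)C)C(C)C)c1
F4 | step 7 | 4-[(2S)-2-(tert-butyldimethylsilyloxymethyl)oxiran-2-yl]-3-hydroxybenzyl pentanoate | CCCCC(=O)OCc1ccc([C@@]2(CO[Si](C)(C)C(C)(C)C)CO2)c(O)c1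
F5 | step 8 | 4-[(2S)-2-(acetoxymethyl)oxiran-2-yl]-3-(triisopropylsilyloxy)benzyl pentanoate | CCCCC(=O)OCc1ccc([C@@]2(COC(C)=O)CO2)c(O[Si](C(C)C)(C(C)C)C(C)C)c1
F6 | step 8 | cesium 2-[(2S)-2-(acetoxymethyl)oxiran-2-yl]-5-(pentanoyloxymethyl)phenoxide | CCCCC(=O)OCc1ccc([C@@]2(COC(C)=O)CO2)c([O-])c1.[Cs+]
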